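**Plan**

1. Retrosynthesis cuts the arene C5–CH2 bond of the methylene bridge first, then the O1–C2 and C3–C3a bonds of the dihydrofuran together (a (3+2) cut to an o-bromophenol and isoprene), then the aryl–acyl bond. The pyrone is cut at its lactone C–O bond to a 3,5-diketo ester.
2. Forward: phloroglucinol is C-acylated, the 4-OH is masked as MOM ether, and one bromine is introduced. The dihydrofuran ring is then closed with isoprene by a Pd-catalysed Heck/allylic-etherification annulation.
3. After MOM removal, the separately made 4-hydroxy-2-pyranone is joined through a one-carbon iminium donor.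
4. Stereochemistry: the acyl α-centre comes from (S)-2-methylbutanoic acid (chiral pool). C2 of the dihydrofuran is set by the chiral Pd catalyst in the key step, through interconverting π-allyl complexes.
5. Enabling feature: C3, C2 and the isopropenyl group are an intact isoprene unit, and the O1–C2 bond is allylic to the isopropenyl C=C, so it can be made by phenoxide attack on a π-allylpalladium.
6. The 4-O-protected acylphloroglucinol has a mirror plane through C1/C4, so bromination gives one isomer and leaves only one OH ortho to Br, the one next to the acyl group (the future O1).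

Key step: step 4

Assumption: the SMILES is read as (2S) at the dihydrofuran carbon and (S) at the acyl α-carbon; the ligand antipode that delivers (2S) in step 4 is to be assigned on the first run, both antipodes being accessible.

**Route**

Step 1
Reactants: 1 (S)-2-methylbutanoic acid; 2 phloroglucinol (anhydrous)
Product: 4 (S)-2-methyl-1-(2,4,6-trihydroxyphenyl)butan-1-one, via (S)-2-methylbutanoyl chloride 3 (not isolated)
Conditions: (COCl)2 (1.05 equiv), cat. DMF, CH2Cl2, 0 °C → rt, volatiles distilled off; then 2, AlCl3 (4 equiv), PhNO2/CH2Cl2, 0 °C → rt; ice/1 M HCl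
Reagents that add atoms: none
Why: Friedel–Crafts C-acylation of the threefold-symmetric triol can give only one mono-ketone, the first acyl group deactivates the ring against a second acylation, and in a Lewis-acidic medium without base the α-stereocentre taken from the chiral pool is not expected to enolise.

Step 2
Reactants: 4 (S)-2-methyl-1-(2,4,6-trihydroxyphenyl)butan-1-one
Product: 5 (S)-1-[2,6-dihydroxy-4-(methoxymethoxy)phenyl]-2-methylbutan-1-one
Conditions: MOMCl (1.05 equiv), i-Pr2NEt (1.2 equiv), CH2Cl2/THF, −20 → 0 °C
Reagents that add atoms: chloromethyl methyl ether (MOMCl), COCCl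
Why: Williamson-type O-alkylation with one equivalent of MOMCl should go to the 4-OH, which is the most acidic hydroxyl (para to the ketone) and the only one that is neither chelated to the carbonyl nor shielded by the branched acyl group.

Step 3
Reactants: 5 (S)-1-[2,6-dihydroxy-4-(methoxymethoxy)phenyl]-2-methylbutan-1-one
Product: 6 (S)-1-[3-bromo-2,6-dihydroxy-4-(methoxymethoxy)phenyl]-2-methylbutan-1-one
Conditions: NBS (1.0 equiv), CH2Cl2, −78 → −20 °C, dark
Reagents that add atoms: N-bromosuccinimide, O=C1CCC(=O)N1Br
Why: Electrophilic aromatic bromination with one equivalent of NBS; C3 and C5 of 5 are equivalent by the mirror plane through C1 and C4, so mono-bromination can give only one regioisomer, with Br between the 2-OH and the OMOM group.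

Step 4
Reactants: 6 (S)-1-[3-bromo-2,6-dihydroxy-4-(methoxymethoxy)phenyl]-2-methylbutan-1-one; 7 isoprene
Product: 8 (2S)-1-[(2S)-6-hydroxy-4-(methoxymethoxy)-2-(prop-1-en-2-yl)-2,3-dihydro-1-benzofuran-7-yl]-2-methylbutan-1-one
Conditions: Pd2(dba)3·CHCl3 (5 mol %), chiral sulfinamide–monophosphine ligand (Sadphos type, e.g. TY-Phos, 15 mol %), NaOPh (2.5 equiv), 7 (6 equiv), PhMe, 60 °C, sealed tube
Reagents that add atoms: none
Why: Oxidative addition of the chiral Pd(0) complex into the C3–Br bond of 6 and syn-carbopalladation of the monosubstituted C3=C4 bond of isoprene (aryl to the terminal CH2, which avoids the methyl-bearing alkene and leads to the more substituted allyl) should give an η3-(1-arylmethyl-2-methylallyl)palladium species, which the neighbouring 2-phenoxide captures at the substituted allyl terminus. The closest known reaction type is the Larock diene heteroannulation of o-halophenols in its enantioselective Heck/Tsuji–Trost form, shown for o-bromophenols with isoprene. The dihydrofuran ring (O1–C2–C3–C3a–C7a) is closed by 5-exo attack of oxygen on the allyl terminus anti to palladium, a formal (3+2) annulation that makes the C3a–C3 and C2–O1 bonds in one operation, while the 7-endo alternative at the CH2 terminus is disfavoured by ring size. The C2 stereocentre is under catalyst control: the two diastereomeric π-allyl complexes can interconvert by η3–η1–η3 slippage at the unsubstituted CH2 terminus, so both alkene-insertion faces should be funnelled by the ligand into the (2S) product, and the remote (S)-acyl centre should have no say. Three selectivities are needed, namely which oxygen closes (only the 2-OH is ortho to the palladated carbon, since the 4-oxygen is masked as MOM ether and the 6-OH cannot reach), which alkene inserts (sterics), and allylic substitution over β-hydride elimination (secured by the stabilised π-allyl and the fast intramolecular capture).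

Step 5
Reactants: 8 (2S)-1-[(2S)-6-hydroxy-4-(methoxymethoxy)-2-(prop-1-en-2-yl)-2,3-dihydro-1-benzofuran-7-yl]-2-methylbutan-1-one
Product: 9 (2S)-1-[(2S)-4,6-dihydroxy-2-(prop-1-en-2-yl)-2,3-dihydro-1-benzofuran-7-yl]-2-methylbutan-1-one
Conditions: HCl (1.25 M in MeOH, cat. to 3 equiv), MeOH, 30–40 °C
Reagents that add atoms: none
Why: Acid-catalysed transacetalisation (methanolysis) of the aryl MOM ether, whose phenol is a good leaving group owing to the para-acyl group, should proceed under dilute acid at or below 40 °C without touching the isopropenyl group, the allylic aryl ether or the α-stereocentre.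

Step 6
Reactants: 10 methyl 3-oxopentanoate; 11 N-methoxy-N-methylpropanamide
Product: 12 methyl 4-methyl-3,5-dioxoheptanoate (racemic at C4, keto/enol mixture)
Conditions: NaH (1.1 equiv), THF, 0 °C; n-BuLi (1.05 equiv), 0 °C; then 11, −78 → 0 °C; 1 M HCl
Reagents that add atoms: none
Why: γ-Acylation of the β-keto ester dianion at its more nucleophilic terminal carbanion (C4) by the Weinreb amide, whose stable tetrahedral adduct prevents proton transfer and over-addition; the new C4 centre is enolisable and is carried as a mixture because it becomes sp2 in the next step.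

Step 7
Reactants: 12 methyl 4-methyl-3,5-dioxoheptanoate
Product: 13 6-ethyl-4-hydroxy-5-methyl-2H-pyran-2-one
Conditions: DBU (1.2 equiv), PhMe, reflux; then 1 M HCl
Reagents that add atoms: none
Why: Base-mediated lactonisation of the 3,5-diketo ester (6-exo-trig attack of the C5 enolate oxygen on the ester with loss of methanol) and tautomerisation should give the aromatic 4-hydroxy-2-pyranone, the standard triketide-to-pyrone cyclisation.

Step 8
Reactants: 13 6-ethyl-4-hydroxy-5-methyl-2H-pyran-2-one; 9 (2S)-1-[(2S)-4,6-dihydroxy-2-(prop-1-en-2-yl)-2,3-dihydro-1-benzofuran-7-yl]-2-methylbutan-1-one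
Product: 16 6-ethyl-4-hydroxy-3-({(2S)-4,6-dihydroxy-7-[(2S)-2-methylbutanoyl]-2-(prop-1-en-2-yl)-2,3-dihydro-1-benzofuran-5-yl}methyl)-5-methyl-2H-pyran-2-one (CNP0261501.1), via pyrone Mannich base 14 (not isolated), via 3-methylidenepyran-2,4-dione 15 (not isolated)
Conditions: 13, Me2N=CH2+ I− (1.05 equiv), MeCN, rt, 1 h; then 9 (1.0 equiv), 40 °C
Reagents that add atoms: Eschenmoser's salt (N,N-dimethylmethyleneiminium iodide), C[N+](C)=C.[I-]
Why: Mannich reaction at pyrone C3, loss of dimethylamine to the 3-methylidene-2,4-dione and conjugate (Friedel–Crafts-type) addition of the only free aromatic carbon of 9 (C5, flanked by two OH groups) should forge the methylene bridge, forming the pyrone Mannich base first should suppress the symmetrical dimers, and no stereocentre is touched under these near-neutral conditions.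

**Compound list**

1 | (S)-2-methylbutanoic acid | O=C(O)[C@@H](C)CC | starting material
2 | phloroglucinol (benzene-1,3,5-triol) | Oc1cc(O)cc(O)c1 | starting material
3 | (S)-2-methylbutanoyl chloride (not isolated) | O=C(Cl)[C@@H](C)CC | intermediate
4 | (S)-2-methyl-1-(2,4,6-trihydroxyphenyl)butan-1-one | Oc1cc(O)c(C(=O)[C@@H](C)CC)c(O)c1 | intermediate
5 | (S)-1-[2,6-dihydroxy-4-(methoxymethoxy)phenyl]-2-methylbutan-1-one | COCOc1cc(O)c(C(=O)[C@@H](C)CC)c(O)c1 | intermediate
6 | (S)-1-[3-bromo-2,6-dihydroxy-4-(methoxymethoxy)phenyl]-2-methylbutan-1-one | COCOc1cc(O)c(C(=O)[C@@H](C)CC)c(O)c1Br | intermediate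
7 | isoprene (2-methylbuta-1,3-diene) | C=CC(C)=C | starting material
8 | (2S)-1-[(2S)-6-hydroxy-4-(methoxymethoxy)-2-(prop-1-en-2-yl)-2,3-dihydro-1-benzofuran-7-yl]-2-methylbutan-1-one | C=C(C)[C@@H]1Cc2c(OCOC)cc(O)c(C(=O)[C@@H](C)CC)c2O1 | intermediate
9 | (2S)-1-[(2S)-4,6-dihydroxy-2-(prop-1-en-2-yl)-2,3-dihydro-1-benzofuran-7-yl]-2-methylbutan-1-one | C=C(C)[C@@H]1Cc2c(O)cc(O)c(C(=O)[C@@H](C)CC)c2O1 | intermediate
10 | methyl 3-oxopentanoate | CCC(=O)CC(=O)OC | starting material
11 | N-methoxy-N-methylpropanamide | CCC(=O)N(C)OC | starting material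
12 | methyl 4-methyl-3,5-dioxoheptanoate (racemic, keto/enol mixture) | CCC(=O)C(C)C(=O)CC(=O)OC | intermediate
13 | 6-ethyl-4-hydroxy-5-methyl-2H-pyran-2-one | CCc1oc(=O)cc(O)c1C | intermediate
14 | 3-[(dimethylamino)methyl]-6-ethyl-4-hydroxy-5-methyl-2H-pyran-2-one (not isolated) | CCc1oc(=O)c(CN(C)C)c(O)c1C | intermediate
15 | 6-ethyl-5-methyl-3-methylidene-2H-pyran-2,4(3H)-dione (not isolated) | CCC1=C(C)C(=O)C(=C)C(=O)O1 | intermediate
16 | 6-ethyl-4-hydroxy-3-({(2S)-4,6-dihydroxy-7-[(2S)-2-methylbutanoyl]-2-(prop-1-en-2-yl)-2,3-dihydro-1-benzofuran-5-yl}methyl)-5-methyl-2H-pyran-2-one | C=C(C)[C@@H]1Cc2c(O)c(Cc3c(O)c(C)c(CC)oc3=O)c(O)c(C(=O)[C@@H](C)CC)c2O1 | target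

**Count and risks**

Total step count: 8. Longest linear sequence: 6 steps (1, 2, 3, 4, 5, 8); the pyrone arm (steps 6, 7) joins at step 8.

Steps most likely to fail:

1. Step 4. Oxidative addition into the doubly ortho-substituted, phenoxide-rich C–Br bond may be slow. The o-acylphenoxide chelate may sequester Pd(II). The π-allyl may drain by β-hydride elimination to an aryl diene. Facial selectivity in the C–O bond formation may be poor, and re-ionisation of the allylic C2–O1 bond of the product may erode the configuration.
Fallback (known epoxide chemistry), setting out from 5 and coming back at 8: C-prenylation at C3 (prenyl bromide, DBU, THF, 0 °C) would give (S)-1-[2,6-dihydroxy-4-(methoxymethoxy)-3-(3-methylbut-2-en-1-yl)phenyl]-2-methylbutan-1-one F1. Acetylation of both phenols (Ac2O, pyridine, DMAP) would give the diacetate 3-(methoxymethoxy)-6-[(2S)-2-methylbutanoyl]-2-(3-methylbut-2-en-1-yl)-1,5-phenylene diacetate F2. Shi epoxidation (fructose-derived ketone of the enantiomeric series that delivers the (R)-epoxide, Oxone, buffered MeCN/dimethoxymethane/H2O, 0 °C) would give the (R)-epoxide 2-{[(2R)-3,3-dimethyloxiran-2-yl]methyl}-3-(methoxymethoxy)-6-[(2S)-2-methylbutanoyl]-1,5-phenylene diacetate F3. K2CO3 in MeOH would remove the acetates, and the freed 2-phenoxide would open the epoxide at its secondary carbon (5-exo-tet, inversion) to the tertiary alcohol (2S)-1-[(2S)-6-hydroxy-2-(2-hydroxypropan-2-yl)-4-(methoxymethoxy)-2,3-dihydro-1-benzofuran-7-yl]-2-methylbutan-1-one F4. Dehydration of the tertiary alcohol towards the methyl groups (Burgess reagent, PhMe, 60 °C) would give 8. The MOM group secures the same choice of oxygen as in the main route.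

2. Step 1. Partial racemisation of the α-stereocentre may occur through enolisation of the ketone–AlCl3 complex or of the acid chloride, and over-acylation is possible.
Fallback (directed lithiation and Weinreb ketone synthesis), setting out from 2 and 1 and coming back at 4: 2 would be converted (MOMCl, NaH, DMF) into 1,3,5-tris(methoxymethoxy)benzene F5, and 1 (CDI, then MeNHOMe·HCl, CH2Cl2) into (S)-N-methoxy-N,2-dimethylbutanamide F6. Ortho-lithiation of F5 between two OMOM groups (n-BuLi, THF, 0 °C) and addition to F6 at −78 °C would give (S)-2-methyl-1-[2,4,6-tris(methoxymethoxy)phenyl]butan-1-one F7 through the chelated tetrahedral adduct, without exposure of the α-centre to acid or free base. Methanolic HCl at room temperature would then remove the three MOM groups to give 4.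

3. Step 8. The electrophile may be captured unselectively (pyrone–pyrone or arene–arene methylene dimers), the methylene bridge may scramble by retro-Mannich/retro-Michael exchange, and the isopropenyl dihydrofuran may suffer acid-induced change from the ammonium salt.
Fallback (reversed roles of the partners), setting out from 9 and 13 and coming back at 16: 9 would be aminomethylated at C5 with Eschenmoser's salt (CH2Cl2, rt, NaHCO3 work-up) and isolated as (2S)-1-[(2S)-5-[(dimethylamino)methyl]-4,6-dihydroxy-2-(prop-1-en-2-yl)-2,3-dihydro-1-benzofuran-7-yl]-2-methylbutan-1-one F8. Heating F8 with 13 (dioxane, 80 °C) would expel dimethylamine to an o-quinone methide of the arene, which pyrone C3 captures by conjugate addition to give 16. No free iminium electrophile then ever meets the pyrone, so pyrone homodimers should be avoided.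

**Further compounds**

F1 | step 4 | (S)-1-[2,6-dihydroxy-4-(methoxymethoxy)-3-(3-methylbut-2-en-1-yl)phenyl]-2-methylbutan-1-one | COCOc1cc(O)c(C(=O)[C@@H](C)CC)c(O)c1CC=C(C)C
F2 | step 4 | 3-(methoxymethoxy)-6-[(2S)-2-methylbutanoyl]-2-(3-methylbut-2-en-1-yl)-1,5-phenylene diacetate | COCOc1cc(OC(C)=O)c(C(=O)[C@@H](C)CC)c(OC(C)=O)c1CC=C(C)C
F3 | step 4 | 2-{[(2R)-3,3-dimethyloxiran-2-yl]methyl}-3-(methoxymethoxy)-6-[(2S)-2-methylbutanoyl]-1,5-phenylene diacetate | COCOc1cc(OC(C)=O)c(C(=O)[C@@H](C)CC)c(OC(C)=O)c1C[C@H]2OC2(C)C
F4 | step 4 | (2S)-1-[(2S)-6-hydroxy-2-(2-hydroxypropan-2-yl)-4-(methoxymethoxy)-2,3-dihydro-1-benzofuran-7-yl]-2-methylbutan-1-one | CC(C)(O)[C@@H]1Cc2c(OCOC)cc(O)c(C(=O)[C@@H](C)CC)c2O1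
F5 | step 1 | 1,3,5-tris(methoxymethoxy)benzene | COCOc1cc(OCOC)cc(OCOC)c1
F6 | step 1 | (S)-N-methoxy-N,2-dimethylbutanamide | CON(C)C(=O)[C@@H](C)CC
F7 | step 1 | (S)-2-methyl-1-[2,4,6-tris(methoxymethoxy)phenyl]butan-1-one | COCOc1cc(OCOC)c(C(=O)[C@@H](C)CC)c(OCOC)c1
F8 | step 8 | (2S)-1-[(2S)-5-[(dimethylamino)methyl]-4,6-dihydroxy-2-(prop-1-en-2-yl)-2,3-dihydro-1-benzofuran-7-yl]-2-methylbutan-1-one | C=C(C)[C@@H]1Cc2c(O)c(CN(C)C)c(O)c(C(=O)[C@@H](C)CC)c2O1
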